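## Structural features

19 is a 2,3-dihydrobenzofuran: a benzene ring fused through C3a and C7a to a five-membered ring made of O1, C2 and C3. The benzene ring carries an acetyl group on C5 and methoxy groups on C6 and C7, so only C4 keeps a hydrogen. C2 (isopropenyl, R) and C3 (angeloyloxy, R) are neighbours, and their substituents are cis on the five-membered ring. The groups around these two carbons are fragile. Loss of the C3 acyloxy group together with the C2 hydrogen gives an aromatic furan, helped by O1 and the C6 methoxy group, which stabilise positive charge at C3. The angelate is the Z isomer and drifts to the E isomer with nucleophiles, radicals or acid; the isopropenyl double bond can move toward C2; the aryl methyl ketone is reducible and enolisable. The real difficulty is to set the cis C2/C3 pair in the right absolute sense on a ring one elimination away from aromaticity, and to bring in three reactive groups in an order in which none spoils the others. The key step uses the position of C3, a carbinol carbon between C3a of the benzene ring and C2. One oxidation level up C3 is a ketone, and C2, lying between O1 and that carbonyl and holding a carboxylate, inverts freely through the flat 3-hydroxybenzofuran enol, so one hydride delivery to C3 can fix both centres. The C2 carboxylate is also the one-carbon seed of the isopropenyl group, and a bromine on C5 holds the place of the acetyl group.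

## Logic of the disconnections

19 ⇒ 16 + 17. The acyl C–O bond at C3 is cut first. The Z enoate is the group least able to survive other reagents, so it is attached last; what remains is a secondary benzylic alcohol and a commercial acid. The forward step must acylate a hindered hydroxyl through 18 without a nucleophilic catalyst, without enough heat to eliminate, and with retention at C3.

16 ⇒ 15. The O–Si bond on C3 is restored. A silyl ether is needed from 9 onward, because a free C3 hydroxyl would be sulfamoylated in 11 → 13 and would open a retro-aldol path in 9 → 11. The forward cleavage must run near neutrality so that the ketone is not enolised and the C3 oxygen is not lost.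

15 ⇒ 13. The C5–C bond of the acetyl group is cut to an aryl bromide and an acetyl anion equivalent (through 14). An aryl ketone would survive neither the hydride transfer 6 → 8 nor the Grignard addition 9 → 11, whereas bromine is inert to both. The forward step needs coupling at an electron-rich C–Br bond beside a methoxy group, and a hydrolysis of 14 mild enough for the silyl ether and the isopropenyl group.

13 ⇒ 11. The C=C bond of the isopropenyl group is traced to the C–O bond of a tertiary carbinol (through 12). This turns the alkene into a group that comes from a carboxylate. The forward elimination must go toward a methyl group and not toward C2–H, which would put the double bond on the ring and invite aromatisation.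

11 ⇒ 9. Both C–CH3 bonds of the carbinol are cut, leaving a C2 methyl ester (through 10). The side chain shrinks to the one-carbon ester that makes the key step possible. The forward addition must be faster than deprotonation at C2, since the C3 silyloxy group is a leaving group β to the ester.

9 ⇒ 8. The O–Si bond is cut to the free cis hydroxy ester. The forward silylation must use a weak, hindered base at low temperature so that C2 is not epimerised.

8 ⇒ 6. This is the key disconnection: the C3–H bond is removed. Both stereocentres vanish, and the precursor is a flat, achiral, aromatic 3-hydroxybenzofuran-2-carboxylate that reacts through 7. The forward step must choose one face of the ketone, deliver hydride anti to the ester, and be slower than C2 inversion. The methyl ester and the bromide are kept in 6 because they are what steps 6 and 8 need and both are inert to the ruthenium hydride.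

6 ⇒ 3 + 4. The C2–C3 bond (Dieckmann condensation) and the O1–C2 bond (phenoxide alkylation) are cut, through 5. The five-membered ring disappears and a salicylate and a two-carbon electrophile remain. Only one ester of 5 can enolise, so the ring closure has one outcome; both bonds are made in one flask.

3 ⇒ 2. The C5–Br bond is cut. The free phenol directs para to itself, to the carbon that becomes C5, so bromination must precede O-alkylation. The forward step must stop at one bromine.

2 ⇒ 1. The methyl ester C–O bond is cut to the commercial acid. The ester is needed as the electrophile in 5 → 6, and it protects against ipso substitution of the carboxyl group during bromination.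

## Other disconnections considered

Alternative 1: The cut is the C3–O bond, replaced in the forward sense by a C3–Si bond made from the benzylic C3–H bond.
- **Forward step.** A1, the diethylhydrosilyl ether of the C2 carbinol branch with the acetyl group held as a dioxolane, would be cyclised with [Ir(cod)OMe]2, 3,4,7,8-tetramethyl-1,10-phenanthroline and norbornene as hydrogen acceptor to the oxasilolane A2. Tamao–Fleming oxidation, with retention at carbon, would then give diol A3.
- **In its favour.** The C2 centre would be set beforehand by robust chemistry (asymmetric epoxidation of a prenyl side chain and ring closure through the phenol oxygen). The tether can reach only the C3–H bond on its own face, so cis is enforced by ring fusion and not by a selectivity ratio; on diastereocontrol this plan is the better one. It also needs no tin reagent, because the acetyl carbon is present from the start.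
- **Against it here.** Silylation of a secondary C–H bond is much slower than that of a methyl group and needs high temperature on an electron-rich arene. The oxidation uses peroxide and fluoride or base next to a ketal. A3 must still pass through the same dehydration and acylation as 11 and 16, with an added acidic ketal cleavage beside the labile C3 ester.
- **Comparison.** The chosen plan rests on a reduction whose facial sense and cis preference are of a well-charted type, whereas A1 → A2 asks an iridium silyl species to insert into a hindered benzylic C–H bond. In step count the two are about equal once the steps to A1 are counted.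

Alternative 2: The cut runs through the benzene ring at C3a–C4 and C7a–C7.
- **Forward step.** The cis lactone A4 would be converted into its silyl ketene acetal A5, which adds in an inverse-demand [4+2] cycloaddition across C3 and C6 of the pyrone A6. The bridged adduct loses CO2 and then tert-butyldimethylsilanol to give A7, which is the same compound as 15.
- **In its favour.** The plan is convergent, and in convergence it is the better one. A6 brings the acetyl and both methoxy groups, so no bromide, no palladium step and no reducible-ketone problem arise. The polarity is matched, since the nucleophilic carbon of A5 meets C6 of A6, which fixes the regiochemistry. From A7 the two plans are identical and equal.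
- **Against it here.** Both stereocentres must be made beforehand in A4 by a separate asymmetric synthesis. They must then survive enolisation of a lactone that carries a leaving group β to the enolate carbon, which invites β-elimination. A6 is not commercial, and its two methoxy groups make the diene less electron-poor, so the cycloaddition and the loss of CO2 would need heat that A5 may not tolerate.
- **Comparison.** The chosen plan creates the stereocentres in the key step on a robust aromatic precursor. Here they are only carried through a step that threatens them. Two multi-step fragments make the total count higher, though the longest linear sequence could be shorter.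

Alternative 3: The cut is the C2–C3 bond.
- **Forward step.** In the keto aldehyde A8, proline would form the enamine on the oxygen-bearing side of the ketone, which attacks the ortho aldehyde in a 5-enolexo aldol to give the cis hydroxy ketone A9.
- **In its favour.** Ring, C–C bond and both stereocentres arise in one metal-free step, whereas step 4 of the chosen plan makes no skeletal bond; on bond-forming economy this plan is the better one. The C2 acetyl group of A9 is one methylenation away from the isopropenyl group, so the regiochemical question of step 7 does not arise, which is also better. A8 should be available in two steps from a commercial salicylaldehyde, and the whole route is about two steps shorter on paper.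
- **Against it here.** A9 is a β-hydroxy ketone whose loss of water gives an aromatic furan, and the amine catalyst can promote this. Enamine aldols of oxygenated ketones usually prefer the anti arrangement in open-chain cases, so cis is not assured. Retro-aldol and epimerisation at the acidic C2 would wear down both selectivities, and the C2 ketone stays epimerisable in later steps.
- **Comparison.** The chosen plan reaches the same cis pattern as an ester, which is less acidic at C2, with both selectivities resting on a known reaction type. It pays for this with more steps and an elimination whose direction must be controlled.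

Key step: step 4

## Route

Remark: 6 is written as the enol in which it should rest and is taken to react through its keto tautomer 7; the (S,S) ligand is assigned from the usual aryl ketone model of this catalyst family, which leads to 3R here. 6 and 8 match 19 in substitution pattern (Br on C5, OMe on C6 and C7) and 8 is cis with (2S,3R), so neither structure needs correction.

Step 1
Reactants: 1 2-hydroxy-3,4-dimethoxybenzoic acid
Product: 2 methyl 2-hydroxy-3,4-dimethoxybenzoate
Conditions: MeOH, H2SO4 (cat.), reflux
Reagents that add atoms: methanol, CO
Why: Fischer esterification; acid-catalysed acyl substitution driven by methanol as solvent, with phenol and aryl ethers untouched. The ester is needed as the Dieckmann electrophile and prevents ipso bromination with loss of CO2 in step 2.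

Step 2
Reactants: 2 methyl 2-hydroxy-3,4-dimethoxybenzoate
Product: 3 methyl 5-bromo-2-hydroxy-3,4-dimethoxybenzoate
Conditions: NBS (1.0 equiv), MeCN, 0 °C → rt
Reagents that add atoms: N-bromosuccinimide, O=C1CCC(=O)N1Br
Why: Electrophilic aromatic bromination; C5 is para to the free phenol, ortho to the 4-methoxy group and meta to the ester. The only other open carbon, C6, is ortho to the ester and activated only by the twisted 3-methoxy group, so one equivalent should give the 5-bromide.

Step 3
Reactants: 3 methyl 5-bromo-2-hydroxy-3,4-dimethoxybenzoate; 4 methyl bromoacetate
Product: 6 methyl 5-bromo-3-hydroxy-6,7-dimethoxybenzofuran-2-carboxylate, via diester 5 (not isolated)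
Conditions: K2CO3, DMF, 50 °C; then t-BuOK, 0 °C → rt; aq. HCl
Reagents that add atoms: none
Why: Williamson ether synthesis then Dieckmann condensation: the phenoxide of 3 displaces bromide from 4, and the enolate of the aryloxyacetate arm of 5 attacks the neighbouring benzoate carbonyl (5-exo-trig) and expels methoxide. Deprotonation of the product to its stabilised enolate pulls the equilibrium over, and only one ester of 5 can enolise; 4 is held at one equivalent so that none is left to alkylate that enolate.

Step 4
Reactants: 6 methyl 5-bromo-3-hydroxy-6,7-dimethoxybenzofuran-2-carboxylate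
Product: 8 methyl (2S,3R)-5-bromo-3-hydroxy-6,7-dimethoxy-2,3-dihydrobenzofuran-2-carboxylate, via keto tautomer 7 (not isolated)
Conditions: RuCl(p-cymene)[(S,S)-TsDPEN] (2 mol%), HCO2H/Et3N (5:2), DMF, 40 °C
Reagents that add atoms: none
Why: Noyori–Ikariya asymmetric transfer hydrogenation with dynamic kinetic resolution, the reaction type known for cyclic α-substituted β-keto esters and 2-substituted benzofuran-3(2H)-ones, applied here to the enol form of such a keto ester. In the formic acid/amine medium enol 6 exchanges with a small share of racemic keto tautomer 7, and the two enantiomers of 7 interconvert through 6 much faster than either is reduced. The hydride RuH(p-cymene)[(S,S)-TsDPEN], remade from formate with loss of CO2, hands hydride to C3 and the N–H proton to the carbonyl oxygen in a six-membered outer-sphere transition state; only the C3–H and O–H bonds form, no ring is closed and no skeletal bond is made. C3 is controlled by the ligand: the benzene ring of 7 lies under the p-cymene ligand (CH/π contact), which for the (S,S) ligand opens the Si face of the ketone and gives 3R. C2 is controlled by the substrate within that transition state: hydride comes in anti to the C2 ester, so the 2S enantiomer of 7 is the fast one and hydroxyl and ester end cis. The step needs enantioface selection, cis selection and racemisation faster than reduction; the first two come from the catalyst and the ester, the third from the aromatic enol, which makes inversion at C2 nearly free. Chemoselectivity is secured by the C5 bromine, which a ruthenium hydride of this kind leaves alone where an acetyl group would be reduced, and the mild medium should spare the β-hydroxy ester from loss of water.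

Step 5
Reactants: 8 methyl (2S,3R)-5-bromo-3-hydroxy-6,7-dimethoxy-2,3-dihydrobenzofuran-2-carboxylate
Product: 9 methyl (2S,3R)-5-bromo-3-[(tert-butyldimethylsilyl)oxy]-6,7-dimethoxy-2,3-dihydrobenzofuran-2-carboxylate
Conditions: TBSOTf, 2,6-lutidine, CH2Cl2, −78 → 0 °C
Reagents that add atoms: tert-butyldimethylsilyl trifluoromethanesulfonate, CC(C)(C)[Si](C)(C)OS(=O)(=O)C(F)(F)F
Why: O-silylation of a secondary alcohol with a silyl triflate and a hindered pyridine base. The base is too weak to deprotonate C2, so neither epimerisation nor β-elimination is expected, and both stereocentres are untouched.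

Step 6
Reactants: 9 methyl (2S,3R)-5-bromo-3-[(tert-butyldimethylsilyl)oxy]-6,7-dimethoxy-2,3-dihydrobenzofuran-2-carboxylate
Product: 11 2-[(2S,3R)-5-bromo-3-[(tert-butyldimethylsilyl)oxy]-6,7-dimethoxy-2,3-dihydrobenzofuran-2-yl]propan-2-ol, via methyl ketone 10 (not isolated)
Conditions: MeMgBr (3 equiv), THF, −78 → 0 °C; aq. NH4Cl
Reagents that add atoms: methylmagnesium bromide, C[Mg]Br
Why: Double Grignard addition to an ester through ketone 10, which is more electrophilic than 9 and is consumed as it forms. An α-alkoxy ester adds MeMgBr faster than it is deprotonated at low temperature and the aryl bromide does not exchange with MeMgBr; C2 and C3 are not touched.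

Step 7
Reactants: 11 2-[(2S,3R)-5-bromo-3-[(tert-butyldimethylsilyl)oxy]-6,7-dimethoxy-2,3-dihydrobenzofuran-2-yl]propan-2-ol
Product: 13 tert-butyl{[(2R,3R)-5-bromo-6,7-dimethoxy-2-(prop-1-en-2-yl)-2,3-dihydrobenzofuran-3-yl]oxy}dimethylsilane, via sulfamate ester 12 (not isolated)
Conditions: Burgess reagent (methyl N-(triethylammoniosulfonyl)carbamate), toluene, rt → 50 °C
Reagents that add atoms: none
Why: Burgess dehydration: the tertiary alcohol forms sulfamate ester 12, which undergoes syn elimination on warming under neutral conditions that spare the silyl ether. Six methyl hydrogens compete with one C2–H that is hindered and sits on a carbon made electron-poor by O1, so loss toward methyl should dominate. The C2 descriptor changes from S to R only because the side chain drops in CIP rank; nothing moves in space.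

Step 8
Reactants: 13 tert-butyl{[(2R,3R)-5-bromo-6,7-dimethoxy-2-(prop-1-en-2-yl)-2,3-dihydrobenzofuran-3-yl]oxy}dimethylsilane
Product: 15 1-[(2R,3R)-3-[(tert-butyldimethylsilyl)oxy]-6,7-dimethoxy-2-(prop-1-en-2-yl)-2,3-dihydrobenzofuran-5-yl]ethan-1-one, via enol ether 14 (not isolated)
Conditions: Bu3Sn(C(OEt)=CH2) (1.5 equiv), Pd(PPh3)4 (5 mol%), toluene, 100 °C; then 1 M HCl, THF, 0 °C
Reagents that add atoms: tributyl(1-ethoxyvinyl)stannane, CCCC[Sn](CCCC)(CCCC)C(=C)OCC; water, O
Why: Stille coupling with an acetyl anion equivalent: oxidative addition of the C5–Br bond to zerovalent palladium, transfer of the 1-ethoxyvinyl group from tin and reductive elimination give 14. Dilute acid then hydrolyses the aryl enol ether (protonation at CH2, addition of water, loss of ethanol) far faster than it attacks the isopropenyl group or the silyl ether.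

Step 9
Reactants: 15 1-[(2R,3R)-3-[(tert-butyldimethylsilyl)oxy]-6,7-dimethoxy-2-(prop-1-en-2-yl)-2,3-dihydrobenzofuran-5-yl]ethan-1-one
Product: 16 1-[(2R,3R)-3-hydroxy-6,7-dimethoxy-2-(prop-1-en-2-yl)-2,3-dihydrobenzofuran-5-yl]ethan-1-one
Conditions: Bu4NF, AcOH, THF, 0 °C → rt
Reagents that add atoms: none
Why: Fluoride-mediated desilylation, driven by the strength of the Si–F bond. Acetic acid buffers the alkoxide so that the aryl methyl ketone is not enolised and the benzylic oxygen is not expelled; the O–Si bond is cleaved, not the C3–O bond, so C3 keeps its configuration.

Step 10
Reactants: 16 1-[(2R,3R)-3-hydroxy-6,7-dimethoxy-2-(prop-1-en-2-yl)-2,3-dihydrobenzofuran-5-yl]ethan-1-one; 17 angelic acid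
Product: 19 (2R,3R)-5-acetyl-6,7-dimethoxy-2-(prop-1-en-2-yl)-2,3-dihydrobenzofuran-3-yl (Z)-2-methylbut-2-enoate, via mixed anhydride 18 (not isolated)
Conditions: 17, 2,4,6-Cl3C6H2COCl, Et3N, toluene, rt; then 16, 70 °C
Reagents that add atoms: none
Why: Yamaguchi esterification: the C3 hydroxyl attacks the angeloyl carbonyl of 18, because the aryl carbonyl is blocked by its two ortho chlorines. No nucleophilic catalyst is used, so the conjugate addition–elimination that would turn the Z enoate into the E isomer has no carrier, and acylation at oxygen retains the C3 configuration.

## Compound list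

1 | 2-hydroxy-3,4-dimethoxybenzoic acid | COc1ccc(C(=O)O)c(O)c1OC | starting material
2 | methyl 2-hydroxy-3,4-dimethoxybenzoate | COC(=O)c1ccc(OC)c(OC)c1O | intermediate
3 | methyl 5-bromo-2-hydroxy-3,4-dimethoxybenzoate | COC(=O)c1cc(Br)c(OC)c(OC)c1O | intermediate
4 | methyl bromoacetate | COC(=O)CBr | starting material
5 | methyl 5-bromo-3,4-dimethoxy-2-(2-methoxy-2-oxoethoxy)benzoate (not isolated) | COC(=O)COc1c(OC)c(OC)c(Br)cc1C(=O)OC | intermediate
6 | methyl 5-bromo-3-hydroxy-6,7-dimethoxybenzofuran-2-carboxylate | COC(=O)c1oc2c(OC)c(OC)c(Br)cc2c1O | intermediate
7 | methyl 5-bromo-6,7-dimethoxy-3-oxo-2,3-dihydrobenzofuran-2-carboxylate, racemic keto tautomer of 6 (not isolated) | COC(=O)C1Oc2c(OC)c(OC)c(Br)cc2C1=O | intermediate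
8 | methyl (2S,3R)-5-bromo-3-hydroxy-6,7-dimethoxy-2,3-dihydrobenzofuran-2-carboxylate (cis) | COC(=O)[C@H]1Oc2c(cc(Br)c(OC)c2OC)[C@H]1O | intermediate
9 | methyl (2S,3R)-5-bromo-3-[(tert-butyldimethylsilyl)oxy]-6,7-dimethoxy-2,3-dihydrobenzofuran-2-carboxylate | COC(=O)[C@H]1Oc2c(cc(Br)c(OC)c2OC)[C@H]1O[Si](C)(C)C(C)(C)C | intermediate
10 | 1-[(2S,3R)-5-bromo-3-[(tert-butyldimethylsilyl)oxy]-6,7-dimethoxy-2,3-dihydrobenzofuran-2-yl]ethan-1-one (not isolated) | CC(=O)[C@H]1Oc2c(cc(Br)c(OC)c2OC)[C@H]1O[Si](C)(C)C(C)(C)C | intermediate
11 | 2-[(2S,3R)-5-bromo-3-[(tert-butyldimethylsilyl)oxy]-6,7-dimethoxy-2,3-dihydrobenzofuran-2-yl]propan-2-ol | CC(C)(O)[C@H]1Oc2c(cc(Br)c(OC)c2OC)[C@H]1O[Si](C)(C)C(C)(C)C | intermediate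
12 | triethylammonium salt of the O-alkyl N-(methoxycarbonyl)sulfamate of 11 (not isolated) | COC(=O)[N-]S(=O)(=O)OC(C)(C)[C@H]1Oc2c(cc(Br)c(OC)c2OC)[C@H]1O[Si](C)(C)C(C)(C)C.CC[NH+](CC)CC | intermediate
13 | tert-butyl{[(2R,3R)-5-bromo-6,7-dimethoxy-2-(prop-1-en-2-yl)-2,3-dihydrobenzofuran-3-yl]oxy}dimethylsilane | C=C(C)[C@H]1Oc2c(cc(Br)c(OC)c2OC)[C@H]1O[Si](C)(C)C(C)(C)C | intermediate
14 | tert-butyl{[(2R,3R)-5-(1-ethoxyethenyl)-6,7-dimethoxy-2-(prop-1-en-2-yl)-2,3-dihydrobenzofuran-3-yl]oxy}dimethylsilane (not isolated) | C=C(C)[C@H]1Oc2c(cc(C(=C)OCC)c(OC)c2OC)[C@H]1O[Si](C)(C)C(C)(C)C | intermediate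
15 | 1-[(2R,3R)-3-[(tert-butyldimethylsilyl)oxy]-6,7-dimethoxy-2-(prop-1-en-2-yl)-2,3-dihydrobenzofuran-5-yl]ethan-1-one | C=C(C)[C@H]1Oc2c(cc(C(C)=O)c(OC)c2OC)[C@H]1O[Si](C)(C)C(C)(C)C | intermediate
16 | 1-[(2R,3R)-3-hydroxy-6,7-dimethoxy-2-(prop-1-en-2-yl)-2,3-dihydrobenzofuran-5-yl]ethan-1-one | C=C(C)[C@H]1Oc2c(cc(C(C)=O)c(OC)c2OC)[C@H]1O | intermediate
17 | angelic acid, (Z)-2-methylbut-2-enoic acid | C/C=C(/C)C(=O)O | starting material
18 | (Z)-2-methylbut-2-enoic 2,4,6-trichlorobenzoic anhydride (not isolated) | C/C=C(/C)C(=O)OC(=O)c1c(Cl)cc(Cl)cc1Cl | intermediate
19 | (2R,3R)-5-acetyl-6,7-dimethoxy-2-(prop-1-en-2-yl)-2,3-dihydrobenzofuran-3-yl (Z)-2-methylbut-2-enoate, CNP0113631.1 | C=C(C)[C@H]1Oc2c(cc(C(C)=O)c(OC)c2OC)[C@H]1OC(=O)/C(C)=C\C | target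

## Step count and least certain steps

Total: 10 steps. Longest linear sequence: 10 steps (1 → 19; 4 and 17 are bought).

The key step, step 4, is the least certain. The most likely failure is slow turnover, because only the small keto share of the enol-stabilised substrate is reducible; long heating could then let the product lose water across C2–C3 or erode the cis and enantiomeric selectivity. If the sense of induction proves opposite to the model, the (R,R) ligand is the remedy within the same step. The fallback gives up the asymmetric catalyst and separates reduction from resolution; it sets out from 6 and comes back at 8.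
- Zn(BH4)2 (Et2O/THF, 0 °C), a chelating and non-basic hydride that should also add anti to the ester, would give the racemic cis hydroxy ester F1.
- Acylative kinetic resolution with a lipase (Candida antarctica lipase B, vinyl acetate, tert-butyl methyl ether) should, by the usual empirical rule for secondary alcohols with the aryl ring as the large group, acetylate the (3S) enantiomer to the acetate of the unwanted enantiomer F2 and leave 8, which goes on to step 5.
- The price is half of the material.

Step 7 is next. What may go wrong is elimination toward C2–H instead of toward a methyl group, which places the double bond on the ring and is followed by loss of the C3 silyloxy group with aromatisation. The reason is that the ring-substituted alkene is the more stable one and the sulfamate has some ion-pair character. The fallback fixes the double bond position by construction; it sets out from 9 and comes back at 13.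
- MeNH(OMe)·HCl and i-PrMgCl (THF, −20 °C) convert 9 into the Weinreb amide F3.
- One equivalent of MeMgBr gives the methyl ketone 10, this time isolated.
- Petasis methylenation with Cp2TiMe2 (toluene, 65 °C), which is not basic and so should neither epimerise C2 nor expel silanol, gives 13.

Step 10 comes third. What may go wrong is isomerisation of the Z double bond to E during activation, or loss of the C3 oxygen with aromatisation under the heat that a hindered alcohol needs without a nucleophilic catalyst. The fallback builds the Z double bond after the ester bond is in place; it sets out from 16 and comes back at 19.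
- 16 is esterified with 2-[bis(2,2,2-trifluoroethoxy)phosphoryl]propanoic acid (DCC, cat. DMAP, CH2Cl2, 0 °C; harmless here because no Z alkene is present yet) to the phosphonate ester F4.
- Still–Gennari olefination with acetaldehyde (KN(SiMe3)2, one equivalent, 18-crown-6, THF, −78 °C) gives 19. The phosphonate is far more acidic than the aryl methyl ketone, so one equivalent of base should be selective.

Step 8 is fourth. What may go wrong is sluggish oxidative addition at the electron-rich C5–Br bond beside a methoxy group, leading to reduction of the bromide or catalyst decay, and partial loss of the silyl group in the acid stage. The fallback uses no palladium and no acid; it sets out from 13 and comes back at 15. Bromine–lithium exchange with t-BuLi (2 equiv, THF, −78 °C), possible because 13 has no electrophilic group, is followed by trapping of the aryllithium with N-methoxy-N-methylacetamide, which gives 15 directly. No new compound arises on this way (entry F0).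

Step 6 is fifth. What may go wrong is deprotonation at C2 followed by β-elimination of silanolate and aromatisation, or migration of the silyl group to the new tertiary alkoxide. The fallback reverses the order of protection and addition; it sets out from 8 and comes back at 11. MeMgBr (4 equiv, THF, −78 → 0 °C) is added to unprotected 8, whose C3 magnesium alkoxide cannot leave, to give the diol F5; TBSCl and imidazole (DMF, rt) then silylate only the secondary hydroxyl and give 11.

## Further compounds

F1 | step 4 | racemic methyl cis-5-bromo-3-hydroxy-6,7-dimethoxy-2,3-dihydrobenzofuran-2-carboxylate (both enantiomers shown) | COC(=O)[C@H]1Oc2c(cc(Br)c(OC)c2OC)[C@H]1O.COC(=O)[C@@H]1Oc2c(cc(Br)c(OC)c2OC)[C@@H]1O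
F2 | step 4 | methyl (2R,3S)-3-acetoxy-5-bromo-6,7-dimethoxy-2,3-dihydrobenzofuran-2-carboxylate | COC(=O)[C@@H]1Oc2c(cc(Br)c(OC)c2OC)[C@@H]1OC(C)=O
F3 | step 7 | (2S,3R)-5-bromo-3-[(tert-butyldimethylsilyl)oxy]-N,6,7-trimethoxy-N-methyl-2,3-dihydrobenzofuran-2-carboxamide | CON(C)C(=O)[C@H]1Oc2c(cc(Br)c(OC)c2OC)[C@H]1O[Si](C)(C)C(C)(C)C
F4 | step 10 | (2R,3R)-5-acetyl-6,7-dimethoxy-2-(prop-1-en-2-yl)-2,3-dihydrobenzofuran-3-yl 2-[bis(2,2,2-trifluoroethoxy)phosphoryl]propanoate (both epimers at the phosphonate carbon) | C=C(C)[C@H]1Oc2c(cc(C(C)=O)c(OC)c2OC)[C@H]1OC(=O)C(C)P(=O)(OCC(F)(F)F)OCC(F)(F)F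
F0 | step 8 | none | none
F5 | step 6 | (2S,3R)-5-bromo-2-(2-hydroxypropan-2-yl)-6,7-dimethoxy-2,3-dihydrobenzofuran-3-ol | CC(C)(O)[C@H]1Oc2c(cc(Br)c(OC)c2OC)[C@H]1O
A1 | alternative 1 | diethyl({2-[(2S)-6,7-dimethoxy-5-(2-methyl-1,3-dioxolan-2-yl)-2,3-dihydrobenzofuran-2-yl]propan-2-yl}oxy)silane | CC[SiH](CC)OC(C)(C)[C@@H]1Cc2cc(C3(C)OCCO3)c(OC)c(OC)c2O1
A2 | alternative 1 | cis-fused diethyl oxasilolane of the 6,7-dimethoxy-5-(2-methyl-1,3-dioxolan-2-yl)-2,3-dihydrobenzofuran (silicon on C3, oxygen on the CMe2 branch) | CC[Si]1(CC)OC(C)(C)[C@H]2Oc3c(OC)c(OC)c(C4(C)OCCO4)cc3[C@H]21
A3 | alternative 1 | (2S,3R)-2-(2-hydroxypropan-2-yl)-6,7-dimethoxy-5-(2-methyl-1,3-dioxolan-2-yl)-2,3-dihydrobenzofuran-3-ol | CC(C)(O)[C@H]1Oc2c(cc(C3(C)OCCO3)c(OC)c2OC)[C@H]1O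
A4 | alternative 2 | (4R,5R)-4-[(tert-butyldimethylsilyl)oxy]-5-(prop-1-en-2-yl)dihydrofuran-2(3H)-one | C=C(C)[C@H]1OC(=O)C[C@H]1O[Si](C)(C)C(C)(C)C
A5 | alternative 2 | tert-butyldimethylsilyl ketene acetal of A4, (2R,3R)-3,5-bis[(tert-butyldimethylsilyl)oxy]-2-(prop-1-en-2-yl)-2,3-dihydrofuran | C=C(C)[C@H]1OC(O[Si](C)(C)C(C)(C)C)=C[C@H]1O[Si](C)(C)C(C)(C)C
A6 | alternative 2 | 5-acetyl-3,4-dimethoxy-2H-pyran-2-one | CC(=O)C1=COC(=O)C(OC)=C1OC
A7 | alternative 2 | (2R,3R)-5-acetyl-3-[(tert-butyldimethylsilyl)oxy]-6,7-dimethoxy-2-(prop-1-en-2-yl)-2,3-dihydrobenzofuran (identical with 15) | C=C(C)[C@H]1Oc2c(cc(C(C)=O)c(OC)c2OC)[C@H]1O[Si](C)(C)C(C)(C)C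
A8 | alternative 3 | 5-bromo-3,4-dimethoxy-2-(2-oxopropoxy)benzaldehyde | CC(=O)COc1c(OC)c(OC)c(Br)cc1C=O
A9 | alternative 3 | 1-[(2S,3R)-5-bromo-3-hydroxy-6,7-dimethoxy-2,3-dihydrobenzofuran-2-yl]ethan-1-one (cis) | CC(=O)[C@H]1Oc2c(cc(Br)c(OC)c2OC)[C@H]1O
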